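At early times the two runs lie nearer together in fractions of the charge than later: at 0.333 d the delta run holds 3.4% as target and the epsilon run 2.6%. By 2.50 d the gap between them is wider, at 11.4% and 7.1%.

all flasks: gas phase 23 mM (held)

|  | substrate | remark | time |
|---|---|---|---|
| delta | 0.34 M | run made earlier |  |
| epsilon | 0.75 M | run made earlier |  |
| flask | 0.50 M |  | 4.0 d |

- delta (time / d: target / %): 0.208: 1.9; 0.333: 3.4; 0.417: 4.1; 0.625: 5.6; 1.04: 7.6; 1.67: 10.5; 2.50: 11.4
- epsilon (time / d: target / %): 0.125: 0.7; 0.333: 2.6; 0.625: 4.4; 1.04: 5.8; 1.67: 6.1; 2.08: 6.9; 2.50: 7.1

(readings scatter by 0.3 percentage points)

- at the start none of the gas phase is in solution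

- spring: doubling the saturation concentration of gas phase, all else as stated
- summer: doubling the transfer coefficient of the gas phase, all else as stated

1. how much target there is at 4.0 d, in percent of the substrate charged
2. the change that raises the amount of target at 4.0 d, in percent of the substrate charged most ("none" if none brings more than 2 percentage points) (spring / summer / none)
3. amount of target at 4.0 d, in percent of the substrate charged, after spring

My reckoning uses the charge exponent, the power by which the fraction reaching target at a fixed time falls as the starting substrate rises. This log-log slope between the two last readings is 0.599. A first round from the delta run to the flask's 0.50 M gives 9.05% at 2.50 d.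

A second round puts that answer back in and carries it on to 4.0 d. That time step, a ratio of 1.60, resembles the last measured one, a ratio of 1.50, over which the two runs grew by a mean factor of 1.12. My estimate is therefore 10.2%.

The forecast differs slightly, with 9.7%, and chooses spring at 15%, saying “That suggests an equilibrium-like limit or a self-limiting loss, not transfer control.”

The flask gives 9.89%. The better change is spring, which reaches 15.5% and adds 5.6 percentage points, against 1.1 points for summer.

    dissolved gas → decomposed reagent (k = 0.0618 /h)
    substrate + dissolved gas → target (k = 0.413 /M/h)
    target ⇌ isomer of the product (K = 0.880, k = 0.0186 /h)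
    gas phase ⇌ dissolved gas, rate k4*(csat - [dissolved gas]) (kL = 0.490 /h)
    2 substrate → homo dimer (k = 0.0694 /M/h)
    dissolved gas + target → over-reacted product (k = 0.0760 /M/h)

Scaled by the charge exponent, which was read from the runs at 2.50 d, the flask's 9.89% becomes 17.1% for the neighbour charged with 0.20 M of substrate and read at the same 4.0 d. That neighbour holds 16.4% of its charge as target, more than the flask. Its homo dimer takes less of the charge than the flask's, at 54.9% against 74.0%.

The data were computed on assumed constants, and the scatter is random.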